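**Retrosynthetic overview**
1. The target is a trans α-methylene γ-lactone acid. With the ring numbered O1, C2 (C=O), C3, C4, C5, the exocyclic CH2 on C3 and the CO2H on C4 are two one-carbon units on the α- and β-carbons of a 5-alkylbutenolide; the plan rests on this.
2. Late unmasking: C3=CH2 from a C3–CH2NMe2 Mannich base (N-methylation, then elimination, last); C4–CO2H from C4–C(SMe)3; OAc from OTBS.
3. Key disconnection: the C4–C(SMe)3 and C3–CH2N bonds are made in one flask on the (R)-butenolide by 1,4-addition of LiC(SMe)3 and capture of the enolate with CH2=NMe2+ I−.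
4. The butenolide comes from a Z-γ-hydroxy enoate, made from the (R)-γ-hydroxy ynoate of a catalytic asymmetric addition of methyl propiolate to 14-silyloxytetradecanal (from 1,14-tetradecanediol).
5. Ring order: the only ring, the γ-lactone, is closed in step 4 and kept to the end; the key step closes no ring.

Key step: step 5

Remark: lactone numbering (O1, C2 carbonyl, C3, C4, C5) is used for all ring compounds; in it the target is (4S,5R), with the C4 carboxyl trans to the C5 chain.
Assumption: the (S,S) ligand in step 3 is taken to deliver the alkynyl group to the aldehyde face that gives the (R)-carbinol; if the sense is the opposite, the (R,R) ligand is used with no other change.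

**Step 1**
Reactants: 1 1,14-tetradecanediol
Product: 2 14-(tert-butyldimethylsilyloxy)tetradecan-1-ol
Conditions: NaH (1.0 equiv), THF, 0 °C to rt; TBSCl (1.0 equiv), rt
Reagents that add atoms: tert-butyldimethylsilyl chloride (TBSCl), CC(C)(C)[Si](C)(C)Cl
Why: O-silylation of the sparingly soluble monosodium alkoxide of a symmetrical diol should favour the mono-silyl ether over the bis-ether; no stereocentre is involved.

**Step 2**
Reactants: 2 14-(tert-butyldimethylsilyloxy)tetradecan-1-ol
Product: 3 14-(tert-butyldimethylsilyloxy)tetradecanal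
Conditions: TEMPO (cat.), PhI(OAc)2, CH2Cl2, rt
Reagents that add atoms: none
Why: Oxoammonium (nitroxyl-catalysed) oxidation of a primary alcohol should stop at the aldehyde and leave the silyl ether untouched.

**Step 3**
Reactants: 3 14-(tert-butyldimethylsilyloxy)tetradecanal; 4 methyl propiolate
Product: 6 methyl (4R)-17-(tert-butyldimethylsilyloxy)-4-hydroxyheptadec-2-ynoate, via methyl 3-(methylzincio)prop-2-ynoate 5 (not isolated)
Conditions: Me2Zn, (S,S)-ProPhenol [2,6-bis{[(S)-2-(hydroxydiphenylmethyl)pyrrolidin-1-yl]methyl}-4-methylphenol] (10 mol %), Ph3P=O (20 mol %), PhMe, 0 °C; aq. NH4Cl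
Reagents that add atoms: none
Why: Catalytic asymmetric alkynylation of an aldehyde by an alkynylzinc, in which Me2Zn deprotonates the propiolate and the dinuclear zinc complex of the chiral amino-alcohol ligand holds aldehyde and alkynyl group on neighbouring zinc centres, so that the ligand alone should set the carbinol carbon (the later C5) as R.

**Step 4**
Reactants: 6 methyl (4R)-17-(tert-butyldimethylsilyloxy)-4-hydroxyheptadec-2-ynoate
Product: 8 (R)-5-[13-(tert-butyldimethylsilyloxy)tridecyl]furan-2(5H)-one, via methyl (2Z,4R)-17-(tert-butyldimethylsilyloxy)-4-hydroxyheptadec-2-enoate 7 (not isolated)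
Conditions: H2 (1 atm), Pd/CaCO3 poisoned with Pb(OAc)2, quinoline, EtOAc, rt; then PPTS (cat.), PhMe, 40 °C
Reagents that add atoms: none
Why: Lindlar-type cis-semihydrogenation should give the Z-enoate, whose hydroxyl and ester are held cis and lactonise (5-exo-trig acyl substitution) with loss of methanol; the carbinol stereocentre is not touched.

**Step 5**
Reactants: 8 (R)-5-[13-(tert-butyldimethylsilyloxy)tridecyl]furan-2(5H)-one; 9 tris(methylthio)methane; 10 dimethyl(methylidene)ammonium iodide
Product: 13 (3R,4S,5R)-5-[13-(tert-butyldimethylsilyloxy)tridecyl]-3-[(dimethylamino)methyl]-4-[tris(methylsulfanyl)methyl]oxolan-2-one, via tris(methylthio)methyllithium 11 (not isolated), via lithium enolate of the conjugate adduct 12 (not isolated)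
Conditions: 9, n-BuLi, THF, −78 °C; add 8, −78 °C; then 10 (dry solid, 2 equiv), −78 to 0 °C; aq. NaHCO3
Reagents that add atoms: none
Why: n-BuLi deprotonates 9 to the sulfur-stabilised, sterically demanding carbanion 11, which adds in Michael fashion to C4 of butenolide 8 to give lithium enolate 12, and 12 is then alkylated at C3 by the iminium ion of 10 in a Mannich reaction, so that the C4–C(SMe)3 and C3–CH2N bonds are made in one flask. The closest known chemistry is the tandem conjugate addition of tris(alkylthio)methyllithium reagents to butenolides with capture of the enolate by carbon electrophiles, together with the Mannich alkylation of lactone enolates by dimethyl(methylidene)ammonium iodide. No ring is closed, the lactone of 8 being carried through unchanged. C4 (S) is controlled by the C5 stereocentre, the carbanion approaching the flat ring on the face opposite the tridecyl chain; C3 (R) is controlled by the new C(SMe)3 group at C4, the iminium ion entering anti to it, which should give the all-trans lactone (C3 is erased in step 9). The step needs 1,4- over 1,2-addition and over γ-deprotonation at C5, which the soft, hindered carbanion at −78 °C should secure, and anti facial selectivity at C4, which the single C5 substituent on the planar butenolide should secure. The chain end is carried as a silyl ether and not as the acetate so that no ester competes for the organolithium.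

**Step 6**
Reactants: 13 (3R,4S,5R)-5-[13-(tert-butyldimethylsilyloxy)tridecyl]-3-[(dimethylamino)methyl]-4-[tris(methylsulfanyl)methyl]oxolan-2-one
Product: 14 (3R,4S,5R)-3-[(dimethylamino)methyl]-5-(13-hydroxytridecyl)-4-[tris(methylsulfanyl)methyl]oxolan-2-one
Conditions: HF·pyridine, pyridine, THF, 0 °C to rt; aq. NaHCO3
Reagents that add atoms: none
Why: Fluoride-driven cleavage of the Si–O bond under non-basic conditions should free the primary alcohol while lactone, orthothioester and Mannich base (only protonated reversibly) stay intact.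

**Step 7**
Reactants: 14 (3R,4S,5R)-3-[(dimethylamino)methyl]-5-(13-hydroxytridecyl)-4-[tris(methylsulfanyl)methyl]oxolan-2-one
Product: 15 (3R,4S,5R)-5-(13-acetoxytridecyl)-3-[(dimethylamino)methyl]-4-[tris(methylsulfanyl)methyl]oxolan-2-one
Conditions: Ac2O, pyridine, DMAP (cat.), CH2Cl2, 0 °C to rt
Reagents that add atoms: acetic anhydride, CC(=O)OC(C)=O
Why: Nucleophile-catalysed acylation of the primary alcohol; the tertiary amine and the orthothioester have no acylable site.

**Step 8**
Reactants: 15 (3R,4S,5R)-5-(13-acetoxytridecyl)-3-[(dimethylamino)methyl]-4-[tris(methylsulfanyl)methyl]oxolan-2-one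
Product: 16 (3R,4S,5R)-5-(13-acetoxytridecyl)-3-[(dimethylamino)methyl]-2-oxooxolane-4-carboxylic acid
Conditions: HgO, BF3·OEt2, THF/H2O (85:15), rt; filter; NaHCO3 to pH 6–7; extract (CHCl3/i-PrOH)
Reagents that add atoms: water, O
Why: Thiophile-assisted hydrolysis of an orthothioester, in which divalent mercury removes the three methylthio groups stepwise (dithiocarbenium ion, thiol ester, acid) in an acidic medium that keeps the amine protonated, so that it neither binds mercury nor eliminates, and that should be too mild at rt to hydrolyse the acetate or the lactone.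

**Step 9**
Reactants: 16 (3R,4S,5R)-5-(13-acetoxytridecyl)-3-[(dimethylamino)methyl]-2-oxooxolane-4-carboxylic acid
Product: 18 (4S,5R)-5-(13-acetoxytridecyl)-3-methylidene-2-oxooxolane-4-carboxylic acid (target CNP0178400.1), via trimethylammonium carboxylate betaine 17 (not isolated)
Conditions: MeI (excess), NaHCO3, MeOH, rt; concentrate; 5% aq. NaHCO3/EtOAc, rt; 1 M HCl to pH 3
Reagents that add atoms: none
Why: Exhaustive N-methylation in methanol (where carboxylate O-alkylation is slow) gives betaine 17, whose acidic C3–H allows bicarbonate-mediated E1cB (Hofmann-type) loss of trimethylamine to reveal the exocyclic methylene, while the carboxylate at C4 disfavours removal of the allylic C4–H, so the 4S centre and the exo position of the double bond should hold.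

**Compound list**
1 | 1,14-tetradecanediol | OCCCCCCCCCCCCCCO | starting material
2 | 14-(tert-butyldimethylsilyloxy)tetradecan-1-ol | OCCCCCCCCCCCCCCO[Si](C)(C)C(C)(C)C | intermediate
3 | 14-(tert-butyldimethylsilyloxy)tetradecanal | O=CCCCCCCCCCCCCCO[Si](C)(C)C(C)(C)C | intermediate
4 | methyl propiolate | C#CC(=O)OC | starting material
5 | methyl 3-(methylzincio)prop-2-ynoate | C[Zn]C#CC(=O)OC | intermediate (not isolated)
6 | methyl (4R)-17-(tert-butyldimethylsilyloxy)-4-hydroxyheptadec-2-ynoate | COC(=O)C#C[C@H](O)CCCCCCCCCCCCCO[Si](C)(C)C(C)(C)C | intermediate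
7 | methyl (2Z,4R)-17-(tert-butyldimethylsilyloxy)-4-hydroxyheptadec-2-enoate | COC(=O)/C=C\[C@H](O)CCCCCCCCCCCCCO[Si](C)(C)C(C)(C)C | intermediate (not isolated)
8 | (R)-5-[13-(tert-butyldimethylsilyloxy)tridecyl]furan-2(5H)-one | O=C1O[C@H](CCCCCCCCCCCCCO[Si](C)(C)C(C)(C)C)C=C1 | intermediate
9 | tris(methylthio)methane | CSC(SC)SC | starting material
10 | dimethyl(methylidene)ammonium iodide | C=[N+](C)C.[I-] | starting material
11 | tris(methylthio)methyllithium | [Li]C(SC)(SC)SC | intermediate (not isolated)
12 | lithium (4S,5R)-5-[13-(tert-butyldimethylsilyloxy)tridecyl]-4-[tris(methylsulfanyl)methyl]-4,5-dihydrofuran-2-olate | [Li]OC1=C[C@H](C(SC)(SC)SC)[C@@H](CCCCCCCCCCCCCO[Si](C)(C)C(C)(C)C)O1 | intermediate (not isolated)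
13 | (3R,4S,5R)-5-[13-(tert-butyldimethylsilyloxy)tridecyl]-3-[(dimethylamino)methyl]-4-[tris(methylsulfanyl)methyl]oxolan-2-one | CN(C)C[C@@H]1C(=O)O[C@H](CCCCCCCCCCCCCO[Si](C)(C)C(C)(C)C)[C@H]1C(SC)(SC)SC | intermediate
14 | (3R,4S,5R)-3-[(dimethylamino)methyl]-5-(13-hydroxytridecyl)-4-[tris(methylsulfanyl)methyl]oxolan-2-one | CN(C)C[C@@H]1C(=O)O[C@H](CCCCCCCCCCCCCO)[C@H]1C(SC)(SC)SC | intermediate
15 | (3R,4S,5R)-5-(13-acetoxytridecyl)-3-[(dimethylamino)methyl]-4-[tris(methylsulfanyl)methyl]oxolan-2-one | CN(C)C[C@@H]1C(=O)O[C@H](CCCCCCCCCCCCCOC(C)=O)[C@H]1C(SC)(SC)SC | intermediate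
16 | (3R,4S,5R)-5-(13-acetoxytridecyl)-3-[(dimethylamino)methyl]-2-oxooxolane-4-carboxylic acid | CN(C)C[C@@H]1C(=O)O[C@H](CCCCCCCCCCCCCOC(C)=O)[C@H]1C(=O)O | intermediate
17 | (3R,4S,5R)-5-(13-acetoxytridecyl)-2-oxo-3-[(trimethylammonio)methyl]oxolane-4-carboxylate | C[N+](C)(C)C[C@@H]1C(=O)O[C@H](CCCCCCCCCCCCCOC(C)=O)[C@H]1C(=O)[O-] | intermediate (not isolated)
18 | (4S,5R)-5-(13-acetoxytridecyl)-3-methylidene-2-oxooxolane-4-carboxylic acid | C=C1C(=O)O[C@H](CCCCCCCCCCCCCOC(C)=O)[C@H]1C(=O)O | target

**Step count**
Total steps: 9. Longest linear sequence: 9 steps (1 to 18).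

**Steps most likely to fail**

Step 5. The enolate 12 may not be captured cleanly by the iminium salt, which is only suspended in THF: proton transfer, slow heterogeneous alkylation or reversal of the conjugate addition on warming would return the simple adduct or mixtures. Deprotonation of 8 at C5 by the carbanion would erode the C5 configuration. The fallback sets out from 8 and 9. The same conjugate addition is run at −78 °C, but enolate 12 is quenched with Me3SiCl to give the silyl ketene acetal {[(4S,5R)-5-[13-(tert-butyldimethylsilyloxy)tridecyl]-4-[tris(methylsulfanyl)methyl]-4,5-dihydrofuran-2-yl]oxy}trimethylsilane F1, which is freed from lithium salts without water. F1 is then treated with 10 in CH2Cl2 at rt, the Mannich reaction of a neutral silyl enol ether with the dissolved iminium salt, and the route is rejoined at 13.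

Step 9. Quaternisation of the zwitterionic amino acid may be sluggish, the carboxylate may be O-methylated, and the base may move the new double bond into the ring (loss of the C4 centre) or add methanol to it. The fallback sets out from 16. The amine is oxidised with mCPBA (NaHCO3 buffer, CH2Cl2, 0 °C) to the N-oxide (3R,4S,5R)-5-(13-acetoxytridecyl)-3-[(dimethyloxidoazaniumyl)methyl]-2-oxooxolane-4-carboxylic acid F2. F2 should undergo Cope elimination at or slightly above rt without added base, releasing N,N-dimethylhydroxylamine, and the route is rejoined at 18.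

Step 3. Enantioselectivity may be insufficient with a long-chain, enolisable aliphatic aldehyde, and self-aldol condensation may compete during the slow catalytic addition. The fallback sets out from 3 and 4. Methyl propiolate is lithiated (n-BuLi, THF, −78 °C) to methyl 3-lithioprop-2-ynoate F3, which adds to 3 to give racemic methyl 17-(tert-butyldimethylsilyloxy)-4-hydroxyheptadec-2-ynoate F4. F4 is oxidised with Dess–Martin periodinane to methyl 17-(tert-butyldimethylsilyloxy)-4-oxoheptadec-2-ynoate F5. Midland reduction of F5 with B-isopinocampheyl-9-borabicyclo[3.3.1]nonane from (+)-α-pinene, the reagent that gives (R)-carbinols from alkynyl ketones, rejoins the route at 6.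

**Further compounds**
F1 | step 5 | {[(4S,5R)-5-[13-(tert-butyldimethylsilyloxy)tridecyl]-4-[tris(methylsulfanyl)methyl]-4,5-dihydrofuran-2-yl]oxy}trimethylsilane | C[Si](C)(C)OC1=C[C@H](C(SC)(SC)SC)[C@@H](CCCCCCCCCCCCCO[Si](C)(C)C(C)(C)C)O1
F2 | step 9 | (3R,4S,5R)-5-(13-acetoxytridecyl)-3-[(dimethyloxidoazaniumyl)methyl]-2-oxooxolane-4-carboxylic acid | C[N+](C)([O-])C[C@@H]1C(=O)O[C@H](CCCCCCCCCCCCCOC(C)=O)[C@H]1C(=O)O
F3 | step 3 | methyl 3-lithioprop-2-ynoate | [Li]C#CC(=O)OC
F4 | step 3 | racemic methyl 17-(tert-butyldimethylsilyloxy)-4-hydroxyheptadec-2-ynoate | COC(=O)C#CC(O)CCCCCCCCCCCCCO[Si](C)(C)C(C)(C)C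
F5 | step 3 | methyl 17-(tert-butyldimethylsilyloxy)-4-oxoheptadec-2-ynoate | COC(=O)C#CC(=O)CCCCCCCCCCCCCO[Si](C)(C)C(C)(C)C
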